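**Strategy.** The route rests on cutting the bond between the quaternary benzylic carbon C1 and the isopropenyl-bearing C2 of the tetralone ring (naphthalene numbering). The key step exploits the peri relationship of the C8 phenol oxygen to C1: oxygen and the first side-chain carbon are tied to C1 as a five-membered lactone, a 3-methylbenzofuran-2(3H)-one, whose acidic C3–H adds under chiral amine–squaramide catalysis to an (E)-4-methylpenta-2,4-dienoyl group on the neighbouring ring carbon. This single intramolecular Michael addition closes the cyclohexanone ring (ring B) and sets both stereocentres. Afterwards the lactone carbon is extended by two carbons to the propanoic acid and the para-methoxyphenol is unmasked to the hydroquinone.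

Key step: step 8

Remark: the sense of asymmetric induction is set by the squaramide; the pseudoenantiomer of the catalyst that furnishes (2aS,3S)-19 is the one used.

Step 1
Reactants: 1 1,3-dimethoxybenzene; 2 acetone
Product: 4 2-(2,6-dimethoxyphenyl)propan-2-ol, via aryllithium 3 (not isolated)
Conditions: n-BuLi, THF, 0 °C to rt; then 2, −78 °C to rt; H2O
Reagents that add atoms: none
Why: Directed ortho-metalation at the carbon between the two methoxy groups and 1,2-addition of the aryllithium to acetone should give the tertiary benzylic alcohol; no stereocenter is formed.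

Step 2
Reactants: 4 2-(2,6-dimethoxyphenyl)propan-2-ol
Product: 5 1,3-dimethoxy-2-(propan-2-yl)benzene
Conditions: Et3SiH, CF3CO2H, CH2Cl2, 0 °C to rt
Reagents that add atoms: none
Why: Ionic hydrogenation: the acid ionizes the tertiary benzylic alcohol and the silane delivers hydride to the cation, which should leave the isopropyl group without touching the aryl ethers.

Step 3
Reactants: 5 1,3-dimethoxy-2-(propan-2-yl)benzene
Product: 8 2,4-dimethoxy-3-(propan-2-yl)phenol, via aryllithium 6 (not isolated), via boronate 7 (not isolated)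
Conditions: n-BuLi, N,N,N′,N′-tetramethylethylenediamine, Et2O, 0 °C to rt; B(OMe)3, −78 °C to rt; H2O2, NaOH (aq), 0 °C; then dilute HCl
Reagents that add atoms: hydrogen peroxide, OO
Why: Ortho-lithiation beside a methoxy group (both ortho sites are equivalent), trapping with the borate and oxidative 1,2-migration from boron to oxygen should install the phenol regiospecifically (lithiation–borylation–oxidation).

Step 4
Reactants: 8 2,4-dimethoxy-3-(propan-2-yl)phenol; 9 ethyl pyruvate
Product: 11 3-hydroxy-5,7-dimethoxy-3-methyl-6-(propan-2-yl)-1-benzofuran-2(3H)-one (racemic), via hydroxy ester 10 (not isolated)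
Conditions: TiCl4 (1.1 equiv), CH2Cl2, −40 °C; then 9, −40 °C to rt; 1 M HCl
Reagents that add atoms: none
Why: The aryloxytitanium trichloride formed in the flask binds the α-keto ester and delivers it to the only free ortho carbon (ortho-selective Friedel–Crafts hydroxyalkylation), after which the hydroxy ester closes to the five-membered aryl lactone; the carbinol stereocenter arises as a racemate and is removed in step 5.

Step 5
Reactants: 11 3-hydroxy-5,7-dimethoxy-3-methyl-6-(propan-2-yl)-1-benzofuran-2(3H)-one
Product: 12 5,7-dimethoxy-3-methyl-6-(propan-2-yl)-1-benzofuran-2(3H)-one (racemic)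
Conditions: SmI2 (2.5 equiv), hexamethylphosphoramide, t-BuOH, THF, rt; dilute HCl
Reagents that add atoms: none
Why: Two single-electron transfers from divalent samarium to the α-oxygenated lactone expel hydroxide and give the aromatic 2-oxidobenzofuran, which is protonated at C3 (reductive α-deoxygenation of an α-hydroxy ester); the C3–H center is racemic and labile, which is what step 8 needs.

Step 6
Reactants: 13 methacrolein; 14 malonic acid
Product: 16 (2E)-4-methylpenta-2,4-dienoic acid, via alkylidenemalonic acid 15 (not isolated)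
Conditions: pyridine, piperidine (cat.), 60 to 90 °C; dilute HCl
Reagents that add atoms: none
Why: Knoevenagel condensation with in-flask decarboxylation (Doebner modification) should give the dienoic acid with the E double bond, the thermodynamically preferred outcome of the decarboxylative elimination.

Step 7
Reactants: 12 5,7-dimethoxy-3-methyl-6-(propan-2-yl)-1-benzofuran-2(3H)-one; 16 (2E)-4-methylpenta-2,4-dienoic acid
Product: 18 5,7-dimethoxy-3-methyl-4-[(2E)-4-methylpenta-2,4-dienoyl]-6-(propan-2-yl)-1-benzofuran-2(3H)-one (racemic), via acid chloride 17 (not isolated)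
Conditions: 16, (COCl)2, N,N-dimethylformamide (cat.), CH2Cl2, 0 °C; then 12, SnCl4, CH2Cl2, −40 to 0 °C; cold aqueous NaH2PO4
Reagents that add atoms: none
Why: Friedel–Crafts acylation at the only unsubstituted ring carbon, which is ortho to one methoxy group and para to the other; the mild Lewis acid at low temperature and a base-free work-up should spare the methyl ethers, the diene and the acidic lactone C–H, and the E geometry of 16 is carried over unchanged.

Step 8
Reactants: 18 5,7-dimethoxy-3-methyl-4-[(2E)-4-methylpenta-2,4-dienoyl]-6-(propan-2-yl)-1-benzofuran-2(3H)-one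
Product: 19 (2aS,3S)-6,8-dimethoxy-2a-methyl-7-(propan-2-yl)-3-(prop-1-en-2-yl)-3,4-dihydro-2H-naphtho[1,8-bc]furan-2,5(2aH)-dione
Conditions: 3-{[3,5-bis(trifluoromethyl)phenyl]amino}-4-[(6′-methoxycinchonan-9-yl)amino]cyclobut-3-ene-1,2-dione (quinidine- or quinine-derived 9-epi-squaramide, 10 mol%, the one pseudoenantiomer that gives 19), toluene (0.02 M), −20 °C, argon
Reagents that add atoms: none
Why: The quinuclidine nitrogen of the bifunctional catalyst deprotonates the acidic C3–H of the benzofuranone to a planar 2-oxidobenzofuran enolate held in a chiral ion pair while the squaramide N–H bonds activate the dienone carbonyl, and C3 then adds to the β-carbon of the tethered (E)-enone (intramolecular Michael addition); the closest known reaction type is the cinchona-amine-catalysed asymmetric Michael addition of 3-alkylbenzofuran-2(3H)-ones to aryl enones, which forms the same kind of quaternary C3–Cβ bond. The cyclohexanone ring closes in a 6-endo-trig mode (the enone C=C lies inside the new ring), and 1,6-addition at the diene terminus is excluded because it would need an eight-membered ring containing a trans double bond. At the quaternary carbon the lactone keeps the carbonyl carbon in the plane of the arene, so the methyl group, which lies where the new bond must form, is pushed to the face opposite the incoming chain. At the adjacent carbon the E geometry keeps the isopropenyl group outside the forming ring (pseudo-equatorial) and moves the inner hydrogen anti to that methyl group, so that methyl and isopropenyl end up cis; this arrangement is also the more stable one, so kinetic and thermodynamic control agree. The absolute configuration is set by which enantiotopic face of the enolate the catalyst leaves open to the enone. The step needs C- over O-alkylation and intra- over intermolecular addition, which the soft enolate carbon, the six-membered ring size and high dilution should secure.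

Step 9
Reactants: 19 (2aS,3S)-6,8-dimethoxy-2a-methyl-7-(propan-2-yl)-3-(prop-1-en-2-yl)-3,4-dihydro-2H-naphtho[1,8-bc]furan-2,5(2aH)-dione; 20 methyl (triphenyl-λ5-phosphanylidene)acetate
Product: 22 methyl (2E)-3-[(1S,2S)-4,8-dihydroxy-5,7-dimethoxy-1-methyl-6-(propan-2-yl)-2-(prop-1-en-2-yl)-1,2,3,4-tetrahydronaphthalen-1-yl]prop-2-enoate (C4 epimers), via lactol 21 (not isolated)
Conditions: i-Bu2AlH (3.2 equiv), CH2Cl2, −78 °C; MeOH; then 20, toluene, rt to 60 °C; KNaC4H4O6 (aq)
Reagents that add atoms: none
Why: Hydride reduces the aryl lactone to the lactol (and the ketone to the carbinol, which also blocks retro-Michael cleavage at the aldehyde stage), and the ring-opened hydroxy aldehyde undergoes Wittig olefination with the stabilized ylide to the E enoate; the two ring stereocenters are not enolizable here and the new carbinol center, formed as a mixture, is oxidized away in step 11.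

Step 10
Reactants: 22 methyl (2E)-3-[(1S,2S)-4,8-dihydroxy-5,7-dimethoxy-1-methyl-6-(propan-2-yl)-2-(prop-1-en-2-yl)-1,2,3,4-tetrahydronaphthalen-1-yl]prop-2-enoate
Product: 23 methyl 3-[(1S,2S)-4,8-dihydroxy-5,7-dimethoxy-1-methyl-6-(propan-2-yl)-2-(prop-1-en-2-yl)-1,2,3,4-tetrahydronaphthalen-1-yl]propanoate (C4 epimers)
Conditions: Cu(OAc)2 (5 mol%), 1,2-bis(diphenylphosphino)benzene (5 mol%), (EtO)2MeSiH (excess), t-BuOH, toluene, rt; NaHCO3 (aq)
Reagents that add atoms: none
Why: Copper hydride generated from the silane adds 1,4 to the enoate and the silyl ketene acetal is protonated (conjugate reduction), which should leave the isolated 1,1-disubstituted alkene untouched because it is not activated by a carbonyl group.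

Step 11
Reactants: 23 methyl 3-[(1S,2S)-4,8-dihydroxy-5,7-dimethoxy-1-methyl-6-(propan-2-yl)-2-(prop-1-en-2-yl)-1,2,3,4-tetrahydronaphthalen-1-yl]propanoate
Product: 24 methyl 3-[(1S,2S)-8-hydroxy-5,7-dimethoxy-1-methyl-4-oxo-6-(propan-2-yl)-2-(prop-1-en-2-yl)-1,2,3,4-tetrahydronaphthalen-1-yl]propanoate
Conditions: MnO2 (activated, excess), CH2Cl2, rt
Reagents that add atoms: none
Why: MnO2 oxidizes the benzylic alcohol back to the aryl ketone on its surface while saturated centers, the isopropenyl group and the hindered phenol should survive; the carbinol stereocenter is removed.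

Step 12
Reactants: 24 methyl 3-[(1S,2S)-8-hydroxy-5,7-dimethoxy-1-methyl-4-oxo-6-(propan-2-yl)-2-(prop-1-en-2-yl)-1,2,3,4-tetrahydronaphthalen-1-yl]propanoate
Product: 25 3-[(1S,2S)-8-hydroxy-5,7-dimethoxy-1-methyl-4-oxo-6-(propan-2-yl)-2-(prop-1-en-2-yl)-1,2,3,4-tetrahydronaphthalen-1-yl]propanoic acid
Conditions: LiOH, THF/H2O, rt; 1 M HCl to pH 4, 0 °C
Reagents that add atoms: water (delivered as hydroxide), O
Why: Saponification of the methyl ester; the ring stereocenters cannot epimerize because the quaternary carbon has no hydrogen and the neighbouring center is β, not α, to the ketone.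

Step 13
Reactants: 25 3-[(1S,2S)-8-hydroxy-5,7-dimethoxy-1-methyl-4-oxo-6-(propan-2-yl)-2-(prop-1-en-2-yl)-1,2,3,4-tetrahydronaphthalen-1-yl]propanoic acid
Product: 27 3-[(1S,2S)-5,8-dihydroxy-7-methoxy-1-methyl-4-oxo-6-(propan-2-yl)-2-(prop-1-en-2-yl)-1,2,3,4-tetrahydronaphthalen-1-yl]propanoic acid (CNP0249049.1), via quinone 26 (not isolated)
Conditions: PhI(OAc)2, MeCN/H2O, 0 °C; then Na2S2O4 (aq), 0 °C, argon
Reagents that add atoms: water, O
Why: The hypervalent iodine reagent oxidizes the para-methoxyphenol, water adds at the methoxy-bearing para carbon and methanol is lost to give the para-quinone (oxidative demethylation), and dithionite reduces the quinone in the same flask to the hydroquinone, so that no acid strong enough to add the peri phenol to the isopropenyl group is ever present.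

**Compound list**

1 | 1,3-dimethoxybenzene | COc1cccc(OC)c1 | starting material
2 | acetone | CC(C)=O | starting material
3 | (2,6-dimethoxyphenyl)lithium | [Li]c1c(OC)cccc1OC | intermediate (not isolated)
4 | 2-(2,6-dimethoxyphenyl)propan-2-ol | COc1cccc(OC)c1C(C)(C)O | intermediate
5 | 1,3-dimethoxy-2-(propan-2-yl)benzene | COc1cccc(OC)c1C(C)C | intermediate
6 | [2,4-dimethoxy-3-(propan-2-yl)phenyl]lithium | [Li]c1ccc(OC)c(C(C)C)c1OC | intermediate (not isolated)
7 | dimethyl [2,4-dimethoxy-3-(propan-2-yl)phenyl]boronate | COB(OC)c1ccc(OC)c(C(C)C)c1OC | intermediate (not isolated)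
8 | 2,4-dimethoxy-3-(propan-2-yl)phenol | COc1ccc(O)c(OC)c1C(C)C | intermediate
9 | ethyl pyruvate (ethyl 2-oxopropanoate) | CCOC(=O)C(C)=O | starting material
10 | ethyl 2-hydroxy-2-[2-hydroxy-3,5-dimethoxy-4-(propan-2-yl)phenyl]propanoate (racemic) | CCOC(=O)C(C)(O)c1cc(OC)c(C(C)C)c(OC)c1O | intermediate (not isolated)
11 | 3-hydroxy-5,7-dimethoxy-3-methyl-6-(propan-2-yl)-1-benzofuran-2(3H)-one (racemic) | CC1(O)C(=O)Oc2c(OC)c(C(C)C)c(OC)cc21 | intermediate
12 | 5,7-dimethoxy-3-methyl-6-(propan-2-yl)-1-benzofuran-2(3H)-one (racemic) | CC1C(=O)Oc2c(OC)c(C(C)C)c(OC)cc21 | intermediate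
13 | methacrolein (2-methylprop-2-enal) | C=C(C)C=O | starting material
14 | malonic acid | OC(=O)CC(=O)O | starting material
15 | 2-(2-methylprop-2-en-1-ylidene)propanedioic acid | C=C(C)C=C(C(=O)O)C(=O)O | intermediate (not isolated)
16 | (2E)-4-methylpenta-2,4-dienoic acid | C=C(C)/C=C/C(=O)O | intermediate
17 | (2E)-4-methylpenta-2,4-dienoyl chloride | C=C(C)/C=C/C(=O)Cl | intermediate (not isolated)
18 | 5,7-dimethoxy-3-methyl-4-[(2E)-4-methylpenta-2,4-dienoyl]-6-(propan-2-yl)-1-benzofuran-2(3H)-one (racemic, C3 labile) | C=C(C)/C=C/C(=O)c1c(OC)c(C(C)C)c(OC)c2OC(=O)C(C)c12 | intermediate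
19 | (2aS,3S)-6,8-dimethoxy-2a-methyl-7-(propan-2-yl)-3-(prop-1-en-2-yl)-3,4-dihydro-2H-naphtho[1,8-bc]furan-2,5(2aH)-dione | C=C(C)[C@@H]1CC(=O)c2c(OC)c(C(C)C)c(OC)c3c2[C@@]1(C)C(=O)O3 | intermediate
20 | methyl (triphenyl-λ5-phosphanylidene)acetate | COC(=O)C=P(c1ccccc1)(c1ccccc1)c1ccccc1 | starting material
21 | (2aS,3S)-6,8-dimethoxy-2a-methyl-7-(propan-2-yl)-3-(prop-1-en-2-yl)-2a,3,4,5-tetrahydro-2H-naphtho[1,8-bc]furan-2,5-diol (epimers at C2 and C5) | C=C(C)[C@@H]1CC(O)c2c(OC)c(C(C)C)c(OC)c3c2[C@@]1(C)C(O)O3 | intermediate (not isolated)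
22 | methyl (2E)-3-[(1S,2S)-4,8-dihydroxy-5,7-dimethoxy-1-methyl-6-(propan-2-yl)-2-(prop-1-en-2-yl)-1,2,3,4-tetrahydronaphthalen-1-yl]prop-2-enoate (C4 epimers) | C=C(C)[C@@H]1CC(O)c2c(OC)c(C(C)C)c(OC)c(O)c2[C@@]1(C)/C=C/C(=O)OC | intermediate
23 | methyl 3-[(1S,2S)-4,8-dihydroxy-5,7-dimethoxy-1-methyl-6-(propan-2-yl)-2-(prop-1-en-2-yl)-1,2,3,4-tetrahydronaphthalen-1-yl]propanoate (C4 epimers) | C=C(C)[C@@H]1CC(O)c2c(OC)c(C(C)C)c(OC)c(O)c2[C@@]1(C)CCC(=O)OC | intermediate
24 | methyl 3-[(1S,2S)-8-hydroxy-5,7-dimethoxy-1-methyl-4-oxo-6-(propan-2-yl)-2-(prop-1-en-2-yl)-1,2,3,4-tetrahydronaphthalen-1-yl]propanoate | C=C(C)[C@@H]1CC(=O)c2c(OC)c(C(C)C)c(OC)c(O)c2[C@@]1(C)CCC(=O)OC | intermediate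
25 | 3-[(1S,2S)-8-hydroxy-5,7-dimethoxy-1-methyl-4-oxo-6-(propan-2-yl)-2-(prop-1-en-2-yl)-1,2,3,4-tetrahydronaphthalen-1-yl]propanoic acid | C=C(C)[C@@H]1CC(=O)c2c(OC)c(C(C)C)c(OC)c(O)c2[C@@]1(C)CCC(=O)O | intermediate
26 | 3-[(1S,2S)-7-methoxy-1-methyl-4,5,8-trioxo-6-(propan-2-yl)-2-(prop-1-en-2-yl)-1,2,3,4,5,8-hexahydronaphthalen-1-yl]propanoic acid | C=C(C)[C@@H]1CC(=O)C2=C(C(=O)C(OC)=C(C(C)C)C2=O)[C@@]1(C)CCC(=O)O | intermediate (not isolated)
27 | 3-[(1S,2S)-5,8-dihydroxy-7-methoxy-1-methyl-4-oxo-6-(propan-2-yl)-2-(prop-1-en-2-yl)-1,2,3,4-tetrahydronaphthalen-1-yl]propanoic acid (CNP0249049.1) | C=C(C)[C@@H]1CC(=O)c2c(O)c(C(C)C)c(OC)c(O)c2[C@@]1(C)CCC(=O)O | target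

**Totals.** Total step count: 13. Longest linear sequence: 12 steps (steps 1–5 and 7–13, from 1,3-dimethoxybenzene); step 6 is a one-step side branch.

**Steps most likely to fail**

Step 8 (key step). The catalyst may not discriminate the two faces of the planar enolate well enough, a base-catalysed background closure may erode the enantiomeric purity, or the strained off-axis approach of the enone to the lactone carbon may slow the closure so that intermolecular addition competes. Fallback: starting from 18, the ring is closed with the achiral base 1,8-diazabicyclo[5.4.0]undec-7-ene (cat., toluene, high dilution) to the racemic keto lactone F1, whose relative configuration is fixed by the same geometric constraints. The enantiomers of F1 are then separated by preparative chromatography on a chiral stationary phase, and the (2aS,3S) enantiomer re-enters the route as 19.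

Step 7. Acylation at the doubly flanked ring carbon may be too slow, which leaves time for acylation of the enolizable lactone or for cationic polymerization of the diene. Fallback: starting from 12, the ring carbon is formylated with Cl2CHOMe and TiCl4 (Rieche formylation) to the aldehyde F2. Methacrolein 13 is converted with CHI3 and CrCl2 (Takai olefination) into (1E)-1-iodo-3-methylbuta-1,3-diene F3. F2 and F3 are joined under Nozaki–Hiyama–Kishi conditions (CrCl2, NiCl2 (cat.), DMSO), which tolerate the acidic lactone, to the dienyl carbinol F4, and oxidation of F4 with MnO2 returns to the route at 18.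

Step 4. The activated keto ester may attack the ring carbon that is ortho and para to the two methoxy groups instead of the carbon ortho to the hydroxyl group (misdirected regiochemistry). Fallback: starting from 8, O-alkylation with (E)-1-bromobut-2-ene and K2CO3 gives the crotyl ether F5. Thermal aromatic Claisen rearrangement (N,N-diethylaniline, 190 °C) can deliver the 1-methylallyl group only to the free ortho carbon and gives the phenol F6. Oxidative cleavage of the vinyl group (OsO4 (cat.), NaIO4, dioxane/H2O) gives the lactol F7, and oxidation with n-Pr4N[RuO4] (cat.) and N-methylmorpholine N-oxide returns to the route at 12, so that steps 4 and 5 are bypassed.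

**Further compounds**

F1 | step 8 | racemic keto lactone (1:1 mixture of 19 and its enantiomer) | C=C(C)[C@@H]1CC(=O)c2c(OC)c(C(C)C)c(OC)c3c2[C@@]1(C)C(=O)O3.C=C(C)[C@H]1CC(=O)c2c(OC)c(C(C)C)c(OC)c3c2[C@]1(C)C(=O)O3
F2 | step 7 | 5,7-dimethoxy-3-methyl-2-oxo-6-(propan-2-yl)-2,3-dihydro-1-benzofuran-4-carbaldehyde (racemic) | CC1C(=O)Oc2c(OC)c(C(C)C)c(OC)c(C=O)c21
F3 | step 7 | (1E)-1-iodo-3-methylbuta-1,3-diene | C=C(C)/C=C/I
F4 | step 7 | 4-[(2E)-1-hydroxy-4-methylpenta-2,4-dien-1-yl]-5,7-dimethoxy-3-methyl-6-(propan-2-yl)-1-benzofuran-2(3H)-one (mixture of diastereomers) | C=C(C)/C=C/C(O)c1c(OC)c(C(C)C)c(OC)c2OC(=O)C(C)c12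
F5 | step 4 | 1-[(2E)-but-2-en-1-yloxy]-2,4-dimethoxy-3-(propan-2-yl)benzene | C/C=C/COc1ccc(OC)c(C(C)C)c1OC
F6 | step 4 | 6-(but-3-en-2-yl)-2,4-dimethoxy-3-(propan-2-yl)phenol (racemic) | C=CC(C)c1cc(OC)c(C(C)C)c(OC)c1O
F7 | step 4 | 5,7-dimethoxy-3-methyl-6-(propan-2-yl)-2,3-dihydro-1-benzofuran-2-ol (racemic, mixture of anomers) | CC1C(O)Oc2c(OC)c(C(C)C)c(OC)cc21
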